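**Retrosynthetic overview**
1. Building blocks: O-benzyl phloretic acid 1 (benzene ring bought intact; no ring is formed at any stage), activated through chloromethyl ester 2 to iodomethyl ester 3, and the commodity C18 α-olefin 1-octadecene 4.
2. Key disconnection: the C18–C19 carbon–carbon bond of the nonadecyl chain, not the ester C–O bond. Iodomethyl ester 3 acts as a one-carbon acyloxymethyl donor and is joined to 4 by a new nickel-hydride anti-Markovnikov hydro(acyloxymethyl)ation, giving benzyl-protected ester 5.
3. Final disconnection: the phenol O–benzyl bond; hydrogenolysis of 5 gives target 6.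
4. The odd C19 chain is thus built from a cheap even-chain olefin plus one carbon.

Assumption: the target has no stereocentre and is achiral, so "single enantiomer" is taken to mean the constitution as drawn; compounds 1 and 4 are taken as commercially available.

**Route**

Step 1
Reactants: 1 3-[4-(benzyloxy)phenyl]propanoic acid
Product: 2 chloromethyl 3-[4-(benzyloxy)phenyl]propanoate
Conditions: ClCH2OSO2Cl (1.2 equiv), NaHCO3 (4 equiv), Bu4NHSO4 (10 mol%), CH2Cl2/H2O 1:1, 0 °C to rt, 2 h
Reagents that add atoms: chloromethyl chlorosulfate, ClCOS(=O)(=O)Cl
Why: Phase-transfer O-alkylation (SN2) of the carboxylate at the CH2 of chloromethyl chlorosulfate works because chlorosulfate is a far better leaving group than chloride, so the chloromethyl ester forms selectively while the benzyl ether is inert; no stereocentre is formed.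

Step 2
Reactants: 2 chloromethyl 3-[4-(benzyloxy)phenyl]propanoate
Product: 3 iodomethyl 3-[4-(benzyloxy)phenyl]propanoate
Conditions: NaI (1.5 equiv), acetone, rt, dark, 3 h; filter, concentrate, use at once
Reagents that add atoms: sodium iodide, [Na+].[I-]
Why: Finkelstein halide exchange (SN2) is fast at the α-acyloxy carbon and is driven by precipitation of NaCl from acetone, giving the weak C–I bond needed for the nickel step; no stereocentre is formed.

Step 3
Reactants: 3 iodomethyl 3-[4-(benzyloxy)phenyl]propanoate; 4 1-octadecene (2 equiv)
Product: 5 nonadecyl 3-[4-(benzyloxy)phenyl]propanoate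
Conditions: NiBr2·diglyme (10 mol%), 4,4'-di-tert-butyl-2,2'-bipyridine (12 mol%), (EtO)2MeSiH (2.5 equiv, added over 2 h), Na2CO3 (2 equiv), DMA/THF 2:1, 25 °C, 16 h, Ar
Reagents that add atoms: none
Why: Proposed new method: a bipyridine-ligated monovalent nickel hydride (from NiBr2, silane and carbonate) inserts 1-octadecene anti-Markovnikov to give octadecyl–nickel, which abstracts iodine from 3; the resulting acyloxymethyl radical (stabilised by the adjacent oxygen, no β-hydrogen) recombines at divalent nickel and C(sp3)–C(sp3) reductive elimination from trivalent nickel forms the C18–C19 bond, delivering the whole nonadecyl ester with no stereocentre formed; the closest known reaction type is nickel-hydride-catalysed anti-Markovnikov reductive hydroalkylation of terminal olefins with alkyl iodides (including 1-haloalkyl esters of secondary carbinols), which has not been shown for halomethyl carboxylates as one-carbon acyloxymethyl donors.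

Step 4
Reactants: 5 nonadecyl 3-[4-(benzyloxy)phenyl]propanoate
Product: 6 nonadecyl 3-(4-hydroxyphenyl)propanoate
Conditions: H2 (1 atm), 10% Pd/C, THF/EtOAc 1:1, rt, 6 h
Reagents that add atoms: none
Why: Heterogeneous palladium-catalysed hydrogenolysis cleaves the benzylic C–O bond to free the phenol while the saturated alkyl ester and the arene are inert; no stereocentre is present.

**Compound list**
1 | 3-[4-(benzyloxy)phenyl]propanoic acid | OC(=O)CCc1ccc(OCc2ccccc2)cc1 | starting material
2 | chloromethyl 3-[4-(benzyloxy)phenyl]propanoate | ClCOC(=O)CCc1ccc(OCc2ccccc2)cc1 | intermediate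
3 | iodomethyl 3-[4-(benzyloxy)phenyl]propanoate | ICOC(=O)CCc1ccc(OCc2ccccc2)cc1 | intermediate
4 | 1-octadecene | CCCCCCCCCCCCCCCCC=C | starting material
5 | nonadecyl 3-[4-(benzyloxy)phenyl]propanoate | CCCCCCCCCCCCCCCCCCCOC(=O)CCc1ccc(OCc2ccccc2)cc1 | intermediate
6 | nonadecyl 3-(4-hydroxyphenyl)propanoate | CCCCCCCCCCCCCCCCCCCOC(=O)CCc1ccc(O)cc1 | target

**Step count**
Total steps: 4. Longest linear sequence: 4 steps (1 → 2 → 3 → 5 → 6).

**Three steps most likely to fail**

Step 3 (proposed new step). Likely failure modes are hydrodeiodination of 3 to the methyl ester, isomerisation of the olefin by the nickel hydride, and homocoupling of the acyloxymethyl radical. The fallback uses known chemistry only; it sets out from 4 and comes back to the route at 5. 1-Octadecene 4 is hydroformylated with linear selectivity (Rh(acac)(CO)2 0.1 mol%, Xantphos 0.4 mol%, CO/H2 1:1 at 10 bar, toluene, 80 °C) to nonadecanal F1. This is reduced (NaBH4, EtOH/THF, 0 °C) to 1-nonadecanol F2, which is recrystallised to linear purity and can also simply be bought. Carbodiimide esterification of F2 with acid 1 (EDC·HCl, DMAP cat., CH2Cl2, rt; Steglich conditions) then gives 5.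

Step 1. The chloromethyl ester can be attacked by a second carboxylate to give the methylene diester, or be hydrolysed in the biphasic medium. The fallback sets out from 1 and comes back at 2. Acid 1 is alkylated with chloromethyl methyl sulfide (Cs2CO3, NaI cat., DMF, rt) to (methylsulfanyl)methyl 3-[4-(benzyloxy)phenyl]propanoate F3. Sulfuryl chloride (SO2Cl2, 1.05 equiv, CH2Cl2, −20 to 0 °C) then replaces the methylsulfanyl group by chloride through a chlorosulfonium intermediate, releasing methanesulfenyl chloride and giving 2. No free carboxylate is present at this stage, so the diester cannot form.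

Step 4. Traces of iodide or nickel carried over from step 3 can poison Pd/C, and the waxy long-chain ester dissolves poorly. The fallback sets out from 5 and comes back at 6. It is a Lewis-acid debenzylation instead of a hydrogenolysis: BCl3 (2 equiv) with pentamethylbenzene (3 equiv) as cation scavenger in CH2Cl2 at −78 °C. This transfers the benzyl group to the scavenger (giving 1-benzyl-2,3,4,5,6-pentamethylbenzene) and leaves the aryl dichloroborinate nonadecyl 3-{4-[(dichloroboranyl)oxy]phenyl}propanoate F4 (not isolated). Cold aqueous quench hydrolyses F4 to 6; the alkyl ester survives at this temperature.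

**Further compounds**
F1 | step 3 | nonadecanal | CCCCCCCCCCCCCCCCCCC=O
F2 | step 3 | 1-nonadecanol | CCCCCCCCCCCCCCCCCCCO
F3 | step 1 | (methylsulfanyl)methyl 3-[4-(benzyloxy)phenyl]propanoate | CSCOC(=O)CCc1ccc(OCc2ccccc2)cc1
F4 | step 4 | nonadecyl 3-{4-[(dichloroboranyl)oxy]phenyl}propanoate | CCCCCCCCCCCCCCCCCCCOC(=O)CCc1ccc(OB(Cl)Cl)cc1
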